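Everything rests on opening upper ring C at C4–C4a, C3–C4 and O1–C2. The feature used is the unbroken chain C4–C3–C2 with its neighbours: C4 joins C4a of ring A to C8 of ring D, C3 carries oxygen, C2 carries ring B and O1. The chain therefore divides into a phenol, the formyl carbon of an aryl aldehyde and an (E)-enol ester of an arylacetaldehyde. In one operation PhB(OH)2 welds 3-(benzyloxy)phenol to perbenzylated gallocatechin-8-carbaldehyde, and the ortho-quinone methide then released takes up the enol pivalate, closing ring C with three bonds and three stereocentres. The enol ester is made geometrically pure from an (E)-alkenylboron compound.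

Key step: step 8

Remarks on the chemistry (assumptions):
- Ring letters: upper unit A (benzo), B (aryl), C (pyran); lower unit D (benzo), E (aryl), F (pyran). The target has the upper unit (2R,3S,4S), that is 2,3-trans and 3,4-trans with ring D on the α face, and the lower unit (2R,3S).
- Precursor design: the lower 3-hydroxyl is benzylated so that boron meets a single hydroxyl in step 8. The enol ester is built stereospecifically instead of by enolisation of an arylacetaldehyde, which would give E/Z mixtures. Pivalate is kept because it is a poor donor and resists acyl transfer.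
- Step 8 fixes the three new stereocentres only relative to one another; the diastereomer from attack on the other face of the methide is assumed to be separable by chromatography after step 8 or step 9.
- (+)-Dihydrorobinetin, needed only in a fallback, is taken to be purchasable.

Step 1
Reactants: 1 (+)-gallocatechin
Product: 2 5,7,3',4',5'-penta-O-benzyl-(+)-gallocatechin (3-OH free; 2R,3S)
Conditions: BnBr (5.5 equiv), K2CO3 (6 equiv), DMF, 0 °C → rt, Ar
Reagents that add atoms: benzyl bromide, BrCc1ccccc1
Why: Williamson ether synthesis in which K2CO3 deprotonates only the five phenols, each phenoxide displaces bromide by SN2, and the secondary alcohol and both stereocentres stay untouched.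

Step 2
Reactants: 2 5,7,3',4',5'-penta-O-benzyl-(+)-gallocatechin
Product: 4 3,5,7,3',4',5'-hexa-O-benzyl-(+)-gallocatechin (2R,3S), via sodium 3-alkoxide 3 (not isolated)
Conditions: NaH (1.5 equiv), DMF, 0 °C; BnBr (1.3 equiv), 0 °C → rt
Reagents that add atoms: benzyl bromide, BrCc1ccccc1
Why: Williamson ether synthesis on the remaining secondary alcohol through alkoxide 3; with every phenol already capped, no base-induced opening of ring F can epimerise C2.

Step 3
Reactants: 4 3,5,7,3',4',5'-hexa-O-benzyl-(+)-gallocatechin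
Product: 5 8-bromo-3,5,7,3',4',5'-hexa-O-benzyl-(+)-gallocatechin (2R,3S)
Conditions: NBS (1.0 equiv), CH2Cl2, −78 °C → rt, dark
Reagents that add atoms: N-bromosuccinimide, BrN1C(=O)CCC1=O
Why: Electrophilic aromatic bromination of the phloroglucinol-type ring D, the most electron-rich arene present, at C8 (between one benzyloxy group and the ring oxygen) rather than at the more crowded C6 (between two benzyloxy groups), as is usual for 5,7-di-O-benzyl flavan-3-ols.

Step 4
Reactants: 5 8-bromo-3,5,7,3',4',5'-hexa-O-benzyl-(+)-gallocatechin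
Product: 8 3,5,7,3',4',5'-hexa-O-benzyl-(+)-gallocatechin-8-carbaldehyde (2R,3S), via 8-lithio arene 6 (not isolated), via lithium aminoalkoxide 7 (not isolated)
Conditions: n-BuLi (1.1 equiv), THF, −78 °C; DMF (3 equiv), −78 → 0 °C; H2O
Reagents that add atoms: N,N-dimethylformamide, CN(C)C=O
Why: Bromine–lithium exchange outruns any deprotonation at −78 °C and gives an aryllithium held by two ortho oxygens, which adds to DMF (Bouveault formylation); adduct 7 persists until aqueous work-up, so no second addition occurs.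

Step 5
Reactants: 9 3,4,5-tris(benzyloxy)benzaldehyde
Product: 11 (E)-2-{2-[3,4,5-tris(benzyloxy)phenyl]ethenyl}-4,4,5,5-tetramethyl-1,3,2-dioxaborolane, via lithium beta-alkoxide adduct 10 (not isolated)
Conditions: CH2(Bpin)2 (1.2 equiv), lithium 2,2,6,6-tetramethylpiperidide (1.2 equiv), THF, 0 °C; 9, −78 °C → rt; H2O
Reagents that add atoms: bis(pinacolato)borylmethane, CC1(C)OB(CB2OC(C)(C)C(C)(C)O2)OC1(C)C
Why: Boron-Wittig olefination in which the alpha-boryl carbanion adds to the aldehyde and adduct 10 loses lithium pinacolborate by syn B–O elimination, which with aromatic aldehydes gives the trans-alkenylboronate and so fixes the (E) geometry later carried into upper C2 and C3.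

Step 6
Reactants: 11 (E)-alkenyl pinacol boronate
Product: 12 potassium (E)-trifluoro{2-[3,4,5-tris(benzyloxy)phenyl]ethenyl}borate
Conditions: KHF2 (4 equiv), MeOH/H2O, rt
Reagents that add atoms: potassium hydrogen difluoride, [K+].[F-].F
Why: Standard exchange of the pinacol ester for fluoride gives the crystalline, air-stable trifluoroborate without touching the alkene geometry.

Step 7
Reactants: 12 potassium (E)-alkenyltrifluoroborate
Product: 13 (E)-2-[3,4,5-tris(benzyloxy)phenyl]ethenyl pivalate
Conditions: t-BuCO2H (1.5 equiv), CuBr (10 mol %), DMAP (0.2 equiv), 4 Å MS, O2 (1 atm), MeCN, 60 °C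
Reagents that add atoms: pivalic acid, CC(C)(C)C(O)=O
Why: Chan–Lam-type oxidative C–O coupling of an alkenyltrifluoroborate with a carboxylic acid, in which transmetallation to copper and reductive elimination from trivalent copper both retain the alkene geometry, so the (E)-borate gives the (E)-enol ester.

Step 8
Reactants: 14 3-(benzyloxy)phenol; 8 hexa-O-benzyl-(+)-gallocatechin-8-carbaldehyde; 13 (E)-2-[3,4,5-tris(benzyloxy)phenyl]ethenyl pivalate
Product: 18 deca-O-benzyl-robinetinidol-(4α→8)-gallocatechin 3-O-pivalate (upper unit 2R,3S,4S; lower unit 2R,3S), via aryl hydrogen phenylboronate 15 (not isolated), via 4-aryl-1,3,2-benzodioxaborin 16 (not isolated), via (E)-ortho-quinone methide 17 (not isolated)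
Conditions: PhB(OH)2 (1.1 equiv), EtCO2H (0.3 equiv), PhMe, reflux, azeotropic removal of H2O; then 13 (2.5 equiv), 110 °C; aq. NaHCO3 work-up
Reagents that add atoms: none
Why: Proposed new method: PhB(OH)2 esterifies phenol 14 to 15, the boron-bound aldehyde 8 is attacked through a six-membered transition state by the ring carbon ortho to the boron-bearing oxygen and para to the benzyloxy group, and loss of water gives benzodioxaborin 16, whose C4–O bond ionises readily on heating because C4 carries the trioxygenated ring D, releasing the (E)-ortho-quinone methide 17 and a phenylboron oxide that returns as PhB(OH)2 on work-up. The closest known reaction type is the PhB(OH)2-mediated three-component chroman synthesis from a phenol, an aldehyde and a styrene, an inverse-electron-demand hetero-Diels–Alder reaction of an ortho-quinone methide; untested here are an enol ester of an arylacetaldehyde as the 2π partner and a hindered, electron-rich aryl aldehyde. Upper ring C closes by an intermolecular asynchronous (4+2) cycloaddition in which O=C–C=C of 17 supplies O1, C8a, C4a and C4 and the alkene of 13 supplies C3 and C2: the pivaloyloxy-bearing carbon bonds to the methide carbon first (C3–C4), and the carbonyl oxygen then bonds to the benzylic carbon (O1–C2). C2 and C3 are fixed relative to each other by the (E) geometry of 13, carried over suprafacially as 2,3-trans, and C4 is fixed relative to C2 by the endo placement of the aryl group of 13 beneath the (E)-methide, which gives 2,4-cis and therefore 3,4-trans, the all-equatorial arrangement that a stepwise closure through a zwitterion would favour as well. The absolute sense (2R,3S,4S) depends on the face of 17 that is attacked, which only the twisted chiral ring D with its unlike ortho flanks (7-benzyloxy against O1 next to C2 of ring F) can bias, so the (2S,3R,4R) diastereomer is expected alongside and is to be removed by chromatography. The step needs ortho-selectivity in the first bond (secured by delivery through boron and by crowding of the position between the two oxygens of 14), oxygen-to-C2 regiochemistry (secured by the 4-benzyloxyphenyl group stabilising positive charge better than the weakly donating, bulky pivaloyloxy group) and endo selectivity (secured by the compact transition state with the aryl group under the heterodiene).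

Step 9
Reactants: 18 deca-O-benzyl-robinetinidol-(4α→8)-gallocatechin 3-O-pivalate
Product: 19 deca-O-benzyl-robinetinidol-(4α→8)-gallocatechin (upper 3-OH free; upper unit 2R,3S,4S; lower unit 2R,3S)
Conditions: LiAlH4 (2 equiv), THF, 0 °C → rt; H2O, aq. NaOH
Reagents that add atoms: none
Why: Hydride reduction cleaves the hindered ester at the acyl carbon and frees the 3-hydroxyl without basic epimerising conditions; benzyl ethers, both chroman rings and the C4–C8 bond are inert to LiAlH4, so no stereocentre is touched.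

Step 10
Reactants: 19 deca-O-benzyl-robinetinidol-(4α→8)-gallocatechin
Product: 20 robinetinidol-(4α→8)-gallocatechin
Conditions: H2 (1 atm), Pd(OH)2/C, THF/MeOH/H2O, rt
Reagents that add atoms: none
Why: Catalytic hydrogenolysis removes all ten O-benzyl groups under neutral conditions, the usual global deprotection of benzylated proanthocyanidins, and the C4–C8 bond and the cyclic benzylic ethers O1–C2 are not cleaved at 1 atm and room temperature.

Compound list

1 | (+)-gallocatechin, (2R,3S)-2-(3,4,5-trihydroxyphenyl)chromane-3,5,7-triol | Oc1cc(O)c2c(c1)O[C@H](c1cc(O)c(O)c(O)c1)[C@@H](O)C2 | starting material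
2 | (2R,3S)-5,7-bis(benzyloxy)-2-[3,4,5-tris(benzyloxy)phenyl]chroman-3-ol | c1c(OCc9ccccc9)cc(OCc9ccccc9)c2c1O[C@H](c3cc(OCc9ccccc9)c(OCc9ccccc9)c(OCc9ccccc9)c3)[C@@H](O)C2 | intermediate
3 | sodium 3-alkoxide of 2 | c1c(OCc9ccccc9)cc(OCc9ccccc9)c2c1O[C@H](c3cc(OCc9ccccc9)c(OCc9ccccc9)c(OCc9ccccc9)c3)[C@@H]([O-])C2.[Na+] | intermediate (not isolated)
4 | (2R,3S)-3,5,7-tris(benzyloxy)-2-[3,4,5-tris(benzyloxy)phenyl]chromane | c1c(OCc9ccccc9)cc(OCc9ccccc9)c2c1O[C@H](c3cc(OCc9ccccc9)c(OCc9ccccc9)c(OCc9ccccc9)c3)[C@@H](OCc9ccccc9)C2 | intermediate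
5 | (2R,3S)-8-bromo-3,5,7-tris(benzyloxy)-2-[3,4,5-tris(benzyloxy)phenyl]chromane | Brc1c(OCc9ccccc9)cc(OCc9ccccc9)c2c1O[C@H](c3cc(OCc9ccccc9)c(OCc9ccccc9)c(OCc9ccccc9)c3)[C@@H](OCc9ccccc9)C2 | intermediate
6 | 8-lithio derivative of 4 (lithium in place of bromine of 5) | [Li]c1c(OCc9ccccc9)cc(OCc9ccccc9)c2c1O[C@H](c3cc(OCc9ccccc9)c(OCc9ccccc9)c(OCc9ccccc9)c3)[C@@H](OCc9ccccc9)C2 | intermediate (not isolated)
7 | lithium (dimethylamino)(lower-unit-8-yl)methanolate, both epimers at the new carbon | [Li]OC(N(C)C)c1c(OCc9ccccc9)cc(OCc9ccccc9)c2c1O[C@H](c3cc(OCc9ccccc9)c(OCc9ccccc9)c(OCc9ccccc9)c3)[C@@H](OCc9ccccc9)C2 | intermediate (not isolated)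
8 | (2R,3S)-3,5,7-tris(benzyloxy)-2-[3,4,5-tris(benzyloxy)phenyl]chromane-8-carbaldehyde | O=Cc1c(OCc9ccccc9)cc(OCc9ccccc9)c2c1O[C@H](c3cc(OCc9ccccc9)c(OCc9ccccc9)c(OCc9ccccc9)c3)[C@@H](OCc9ccccc9)C2 | intermediate
9 | 3,4,5-tris(benzyloxy)benzaldehyde | O=Cc1cc(OCc2ccccc2)c(OCc2ccccc2)c(OCc2ccccc2)c1 | starting material
10 | lithium 2,2-bis(4,4,5,5-tetramethyl-1,3,2-dioxaborolan-2-yl)-1-[3,4,5-tris(benzyloxy)phenyl]ethanolate, racemic | [Li]OC(c1cc(OCc2ccccc2)c(OCc2ccccc2)c(OCc2ccccc2)c1)C(B1OC(C)(C)C(C)(C)O1)B1OC(C)(C)C(C)(C)O1 | intermediate (not isolated)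
11 | (E)-2-{2-[3,4,5-tris(benzyloxy)phenyl]ethenyl}-4,4,5,5-tetramethyl-1,3,2-dioxaborolane | CC1(C)OB(/C=C/c2cc(OCc3ccccc3)c(OCc3ccccc3)c(OCc3ccccc3)c2)OC1(C)C | intermediate
12 | potassium (E)-trifluoro{2-[3,4,5-tris(benzyloxy)phenyl]ethenyl}borate | [K+].F[B-](F)(F)/C=C/c1cc(OCc2ccccc2)c(OCc2ccccc2)c(OCc2ccccc2)c1 | intermediate
13 | (E)-2-[3,4,5-tris(benzyloxy)phenyl]ethenyl pivalate | CC(C)(C)C(=O)O/C=C/c1cc(OCc2ccccc2)c(OCc2ccccc2)c(OCc2ccccc2)c1 | intermediate
14 | 3-(benzyloxy)phenol | Oc1cccc(OCc2ccccc2)c1 | starting material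
15 | 3-(benzyloxy)phenyl hydrogen phenylboronate | OB(c1ccccc1)Oc1cccc(OCc2ccccc2)c1 | intermediate (not isolated)
16 | 7-(benzyloxy)-2-phenyl-4-(lower-unit-8-yl)-4H-1,3,2-benzodioxaborin, both C4 epimers, lower unit (2R,3S) | c1ccccc1B1Oc2cc(OCc9ccccc9)ccc2C(O1)c1c(OCc9ccccc9)cc(OCc9ccccc9)c2c1O[C@H](c3cc(OCc9ccccc9)c(OCc9ccccc9)c(OCc9ccccc9)c3)[C@@H](OCc9ccccc9)C2 | intermediate (not isolated)
17 | (E)-3-(benzyloxy)-6-[(lower-unit-8-yl)methylidene]cyclohexa-2,4-dien-1-one, aryl group anti to the carbonyl, lower unit (2R,3S) | c1(/C=C3/C(=O)C=C(OCc9ccccc9)C=C3)c(OCc9ccccc9)cc(OCc9ccccc9)c2c1O[C@H](c3cc(OCc9ccccc9)c(OCc9ccccc9)c(OCc9ccccc9)c3)[C@@H](OCc9ccccc9)C2 | intermediate (not isolated)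
18 | (2R,3S,4S)-7-(benzyloxy)-2-[3,4,5-tris(benzyloxy)phenyl]-4-{(2R,3S)-3,5,7-tris(benzyloxy)-2-[3,4,5-tris(benzyloxy)phenyl]chroman-8-yl}chroman-3-yl pivalate | O(Cc9ccccc9)c1ccc2c(c1)O[C@H](c3cc(OCc9ccccc9)c(OCc9ccccc9)c(OCc9ccccc9)c3)[C@@H](OC(=O)C(C)(C)C)[C@@H]2c1c(OCc9ccccc9)cc(OCc9ccccc9)c2c1O[C@H](c3cc(OCc9ccccc9)c(OCc9ccccc9)c(OCc9ccccc9)c3)[C@@H](OCc9ccccc9)C2 | intermediate
19 | (2R,3S,4S)-7-(benzyloxy)-2-[3,4,5-tris(benzyloxy)phenyl]-4-{(2R,3S)-3,5,7-tris(benzyloxy)-2-[3,4,5-tris(benzyloxy)phenyl]chroman-8-yl}chroman-3-ol | O(Cc9ccccc9)c1ccc2c(c1)O[C@H](c3cc(OCc9ccccc9)c(OCc9ccccc9)c(OCc9ccccc9)c3)[C@@H](O)[C@@H]2c1c(OCc9ccccc9)cc(OCc9ccccc9)c2c1O[C@H](c3cc(OCc9ccccc9)c(OCc9ccccc9)c(OCc9ccccc9)c3)[C@@H](OCc9ccccc9)C2 | intermediate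
20 | robinetinidol-(4α→8)-gallocatechin, upper unit (2R,3S,4S), lower unit (2R,3S) | Oc1ccc2c(c1)O[C@H](c1cc(O)c(O)c(O)c1)[C@@H](O)[C@@H]2c1c(O)cc(O)c2c1O[C@H](c1cc(O)c(O)c(O)c1)[C@@H](O)C2 | target

Total step count: 10. Longest linear sequence: 7 steps (steps 1, 2, 3, 4, 8, 9, 10 from (+)-gallocatechin).

Steps most likely to fail

Step 8. The methide may be consumed by the electron-rich arenes present or by a second phenol before the weakly nucleophilic enol ester adds. The dienophile may add with reversed regiochemistry or lose its geometry in a stepwise pathway. Attack on the two faces of the methide may be nearly equal. The fallback uses known chemistry, sets out from 4 and rejoins the route at 19. (+)-Dihydrorobinetin F1 (bought, 2R,3R) is benzylated on its four phenols with BnBr and K2CO3 in DMF to 7,3',4',5'-tetra-O-benzyl-dihydrorobinetin F2. NaBH4 in THF/EtOH reduces the ketone to the 2,3-trans-3,4-trans flavan-3,4-diol F3. F3 is then ionised at C4 with BF3·OEt2 (or TMSOTf) in CH2Cl2 at low temperature in the presence of an excess of 4. The benzylic cation, stabilised by the 7-benzyloxy group, is captured by C8 of ring D from the face opposite the 3-hydroxyl, the Friedel–Crafts condensation long used to assemble proanthocyanidins. This gives 19; the 4β epimer and any C6-linked isomer are removed by chromatography, and step 10 follows.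

Step 7. Protodeboronation and oxidative homocoupling of the electron-rich alkenylboron species may outrun C–O bond formation with the hindered carboxylate. The fallback sets out from 11 and rejoins at 13. Oxidation of 11 with NaBO3·4H2O in THF/H2O gives 2-[3,4,5-tris(benzyloxy)phenyl]acetaldehyde F4 through its enol. O-acylation of F4 under enolising conditions (pivalic anhydride, Et3N, catalytic DMAP, THF, reflux) gives the enol pivalates as an E/Z mixture. Chromatography or crystallisation separates 13 from the (Z)-enol pivalate F5, which is set aside.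

Step 1. The pyrogallol ring may oxidise in air as its phenoxide, and the phloroglucinol ring may be C-benzylated under base. The fallback sets out from 1 and rejoins at 4, replacing steps 1 and 2. Ac2O in pyridine gives hexa-O-acetyl-(+)-gallocatechin F6. NaH, BnBr and a measured amount of water in DMF at 0 °C → rt then cleave the acetates one after another and benzylate each oxide as it is freed, so that no polyphenolate accumulates. With excess base and halide the 3-oxygen is benzylated as well, giving 4.

Further compounds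

F1 | step 8 | (+)-dihydrorobinetin, (2R,3R)-3,7-dihydroxy-2-(3,4,5-trihydroxyphenyl)chroman-4-one (bought) | Oc1ccc2c(c1)O[C@H](c3cc(O)c(O)c(O)c3)[C@@H](O)C2=O
F2 | step 8 | (2R,3R)-7-(benzyloxy)-3-hydroxy-2-[3,4,5-tris(benzyloxy)phenyl]chroman-4-one | O(Cc9ccccc9)c1ccc2c(c1)O[C@H](c3cc(OCc9ccccc9)c(OCc9ccccc9)c(OCc9ccccc9)c3)[C@@H](O)C2=O
F3 | step 8 | (2R,3S,4R)-7-(benzyloxy)-2-[3,4,5-tris(benzyloxy)phenyl]chromane-3,4-diol | O(Cc9ccccc9)c1ccc2c(c1)O[C@H](c3cc(OCc9ccccc9)c(OCc9ccccc9)c(OCc9ccccc9)c3)[C@@H](O)[C@@H]2O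
F4 | step 7 | 2-[3,4,5-tris(benzyloxy)phenyl]acetaldehyde | O=CCc1cc(OCc2ccccc2)c(OCc2ccccc2)c(OCc2ccccc2)c1
F5 | step 7 | (Z)-2-[3,4,5-tris(benzyloxy)phenyl]ethenyl pivalate | C(/OC(=O)C(C)(C)C)=C/c1cc(OCc2ccccc2)c(OCc2ccccc2)c(OCc2ccccc2)c1
F6 | step 1 | hexa-O-acetyl-(+)-gallocatechin (2R,3S) | CC(=O)Oc1cc(OC(C)=O)c2c(c1)O[C@H](c3cc(OC(C)=O)c(OC(C)=O)c(OC(C)=O)c3)[C@@H](OC(C)=O)C2
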